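**Retrosynthetic overview**
- The target is cut at C11=C12 and C11'=C12' (two Wittig reactions) into a ring A C20 phosphonium salt, the C10 trienedial and a ring B C20 phosphonium salt; the CH2OH of ring B is carried as a methyl ester and reduced last.
- Feature used for ring A (C1 gem-dimethyl, C2 with the prenyl group, C3, C4=C5 with methyl on C5, C6 with the polyene): the first two prenyl carbons, Ca (CH2) and Cb (CH=), can be drawn as a ketone bridge from C2 to C5, so ring A is one ring of a 6-vinylbicyclo[2.2.2]octan-2-one. Norrish type 1 cleavage of C5–C(=O) gives back C4=C5 and C2–CH2–CHO, and the bridge fixes C2 and C6 cis.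
- The bicycle comes from a Diels–Alder reaction of a 2-silyloxy-6-vinylcyclohexa-1,3-diene (C5=Cb–Ca=C2) with phenyl vinyl sulfone (C3, C4) anti to the C6 vinyl group; the diene comes from 4,4-dimethylcyclohexenone by dehydrogenation, enantioselective Rh vinylation, methylation and silylation.
- Ring B (C2'/C6' trans) is the carbocycle of 2,4,4-trimethylcyclohexadienone: C2' by Rh-catalysed vinylation, C6' by trans conjugate vinylation with enolate triflation, C4'=C5' by triflate reduction, side chain by hydroboration, oxidation and Wittig reaction.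
- Ring order: the ring B carbocycle is bought, ring A is closed in the cycloaddition and released from the bicycle by photolysis; both vinyl groups are then extended by cross-metathesis, vinyl Grignard addition and PPh3·HBr.

Key step: step 5

Remark on labels: carotenoid numbering is used (ring A C1–C6, chain C7–C15, primes for the ring B half); Ca and Cb are the CH2 and CH= carbons of the prenyl group on C2.
Assumption: the Ph-bod* rhodium catalysts are taken to attack the two dienones with the facial sense known for cyclohex-2-enone; if the sense is the reverse, the ligand antipodes are exchanged between steps 2 and 14.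
Assumption: 2,4,4-trimethylcyclohex-2-en-1-one and (2E,4E,6E)-2,7-dimethylocta-2,4,6-trienedial are taken as catalogue compounds.

**Ring A half**

Step 1
Reactants: 1 4,4-dimethylcyclohex-2-en-1-one
Product: 2 4,4-dimethylcyclohexa-2,5-dien-1-one
Conditions: DDQ (1.2 equiv), TsOH·H2O (cat.), 1,4-dioxane, reflux
Reagents that add atoms: none
Why: Quinone dehydrogenation of a 4,4-disubstituted cyclohexenone (hydride abstraction from C5 of the dienol) is the standard route to the cross-conjugated dienone, which cannot aromatise because C4 is quaternary.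

Step 2
Reactants: 2 4,4-dimethylcyclohexa-2,5-dien-1-one; 3 potassium vinyltrifluoroborate
Product: 4 (5S)-5-ethenyl-4,4-dimethylcyclohex-2-en-1-one
Conditions: [Rh(C2H4)2Cl]2 (2.5 mol %), (S,S)-Ph-bod* [(1S,4S)-2,5-diphenylbicyclo[2.2.2]octa-2,5-diene] (5.5 mol %), Et3N, dioxane/H2O 10:1, 50 °C
Reagents that add atoms: potassium vinyltrifluoroborate, [K+].C=C[B-](F)(F)F
Why: Rhodium-catalysed asymmetric conjugate addition of an alkenylboron reagent (transmetalation to a vinylrhodium species, enantioface-selective insertion of one of the two homotopic enone units, hydrolysis of the rhodium enolate) desymmetrises the dienone and sets the C5 centre (later ring A C6) as S under control of the chiral diene ligand.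

Step 3
Reactants: 4 (5S)-5-ethenyl-4,4-dimethylcyclohex-2-en-1-one; 5 iodomethane
Product: 7 (5R,6R)-5-ethenyl-4,4,6-trimethylcyclohex-2-en-1-one, via lithium dienolate 6 (not isolated)
Conditions: LiN(iPr)2 (1.05 equiv), THF, −78 °C; then MeI, −78 → 0 °C
Reagents that add atoms: iodomethane, CI
Why: Kinetic α'-deprotonation of the enone (no γ-hydrogen exists because C4 is quaternary) and SN2 methylation of the cross-conjugated enolate should place the methyl group anti to the neighbouring vinyl group, although this new C6 centre is erased again in step 4.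

Step 4
Reactants: 7 (5R,6R)-5-ethenyl-4,4,6-trimethylcyclohex-2-en-1-one; 8 tert-butyldimethylsilyl trifluoromethanesulfonate
Product: 9 tert-butyl{[(6S)-6-ethenyl-1,5,5-trimethylcyclohexa-1,3-dien-2-yl]oxy}dimethylsilane
Conditions: TBSOTf (1.3 equiv), Et3N (2 equiv), CH2Cl2, 0 °C → rt
Reagents that add atoms: tert-butyldimethylsilyl trifluoromethanesulfonate, CC(C)(C)[Si](C)(C)OS(=O)(=O)C(F)(F)F
Why: Soft enolisation and O-silylation of an enone whose only acidic hydrogen is the α' one gives the cross-conjugated 2-silyloxy-1,3-diene regiospecifically and leaves the vinyl-bearing stereocentre untouched.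

Step 5
Reactants: 9 tert-butyl{[(6S)-6-ethenyl-1,5,5-trimethylcyclohexa-1,3-dien-2-yl]oxy}dimethylsilane; 10 phenyl vinyl sulfone
Product: 11 tert-butyl{[6-ethenyl-1,5,5-trimethyl-8-(phenylsulfonyl)bicyclo[2.2.2]oct-2-en-2-yl]oxy}dimethylsilane (vinyl and sulfonyl both syn to the C2=C3 enol ether bridge)
Conditions: 10 (2 equiv), BHT (cat.), Et3N (0.1 equiv), toluene, 120 °C, sealed tube
Reagents that add atoms: phenyl vinyl sulfone, C=CS(=O)(=O)c1ccccc1
Why: The electron-rich 2-silyloxy-1,3-diene (C5=Cb–Ca=C2) and the electron-poor vinyl sulfone should combine in a thermal, concerted but asynchronous [4+2] cycloaddition, the known class being Diels–Alder reactions of 2-silyloxycyclohexa-1,3-dienes with vinyl sulfones as ethylene equivalents. Ring A (C1–C6) closes by suprafacial addition across the diene termini: C5, which carries the largest HOMO coefficient, bonds to the sulfone CH2 carbon (C4) and C2 bonds to the sulfonyl-bearing carbon (C3), while the old ring becomes the Ca=Cb and C1–C6 bridges of a bicyclo[2.2.2]octene. The two bridgehead centres C2 and C5 are set together by the face of attack, which is controlled by the C6 stereocentre: the dienophile passes the C6 hydrogen and not the C6 vinyl group, so vinyl ends syn to the Ca=Cb bridge. The C3 sulfonyl centre is expected endo through secondary orbital overlap. Only the π-facial selectivity is needed, because regiochemistry and the C3 configuration are erased when the sulfone is removed in step 6. The gem-dimethyl group at C1 puts one methyl on each face and should slow the reaction without biasing it.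

Step 6
Reactants: 11 Diels–Alder adduct
Product: 12 tert-butyl{[6-ethenyl-1,5,5-trimethylbicyclo[2.2.2]oct-2-en-2-yl]oxy}dimethylsilane
Conditions: 6% Na(Hg), Na2HPO4, MeOH/THF 1:1, −20 °C
Reagents that add atoms: none
Why: Reductive desulfonylation by single-electron transfer (loss of benzenesulfinate, then reduction and protonation at C3) removes the activating group, while the silyl enol ether keeps the future ketone out of reach of the reductant and the unactivated vinyl group is inert.

Step 7
Reactants: 12 desulfonylated silyl enol ether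
Product: 13 6-ethenyl-1,5,5-trimethylbicyclo[2.2.2]octan-2-one (vinyl syn to the carbonyl bridge)
Conditions: 1 M HCl, THF, 0 °C → rt
Reagents that add atoms: none
Why: Acid hydrolysis of the silyl enol ether (C-protonation at Ca, loss of silanol) unveils the ketone at Cb next to the quaternary bridgehead C5 without touching a stereocentre.

Step 8
Reactants: 13 6-ethenyl-1,5,5-trimethylbicyclo[2.2.2]octan-2-one
Product: 14 2-[(1R,5R)-5-ethenyl-4,6,6-trimethylcyclohex-3-en-1-yl]acetaldehyde
Conditions: hν (λ about 300 nm, Pyrex filter), degassed benzene (0.01 M), rt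
Reagents that add atoms: none
Why: Norrish type 1 α-cleavage should occur at the more substituted C5–C(=O) bond to give a tertiary alkyl/acyl radical pair, and the acyl radical on the arm at C2 then abstracts through a six-membered transition state the C4 hydrogen on its own ring face (the C6 hydrogen lies on the opposite face), which forms the C4=C5 alkene and the CH2–CHO arm in one event and leaves C2 and C6 cis.

Step 9
Reactants: 14 2-[(1R,5R)-5-ethenyl-4,6,6-trimethylcyclohex-3-en-1-yl]acetaldehyde; 15 methyl vinyl ketone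
Product: 16 2-{(1R,5R)-4,6,6-trimethyl-5-[(1E)-3-oxobut-1-en-1-yl]cyclohex-3-en-1-yl}acetaldehyde
Conditions: 15 (5 equiv), second-generation Hoveyda–Grubbs catalyst (5 mol %), 1,4-benzoquinone (10 mol %), CH2Cl2, 40 °C
Reagents that add atoms: methyl vinyl ketone, CC(=O)C=C
Why: Olefin cross-metathesis between the only monosubstituted alkene (C7=C8) and an electron-poor enone partner that does not homodimerise should give the E-enone under thermodynamic control, the trisubstituted ring alkene and the aldehyde being inert to the ruthenium carbene.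

Step 10
Reactants: 16 keto aldehyde; 17 isopropyltriphenylphosphonium iodide
Product: 19 (3E)-4-[(1R,5S)-2,6,6-trimethyl-5-(3-methylbut-2-en-1-yl)cyclohex-2-en-1-yl]but-3-en-2-one, via isopropylidenetriphenylphosphorane 18 (not isolated)
Conditions: 17 (1.05 equiv), n-BuLi, THF, 0 °C; then 16, −78 → −20 °C
Reagents that add atoms: isopropyltriphenylphosphonium iodide, CC(C)[P+](c1ccccc1)(c1ccccc1)c1ccccc1.[I-]
Why: Wittig olefination with a non-stabilised ylide is much faster at the unhindered aldehyde than at the conjugated methyl ketone at low temperature and delivers the isopropylidene end of the prenyl group, which has no geometry to control.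

Step 11
Reactants: 19 2-prenyl-α-ionone analogue; 20 vinylmagnesium bromide
Product: 21 (1E)-3-methyl-1-[(1R,5S)-2,6,6-trimethyl-5-(3-methylbut-2-en-1-yl)cyclohex-2-en-1-yl]penta-1,4-dien-3-ol (both carbinol epimers)
Conditions: CH2=CHMgBr (1.3 equiv), THF, −78 → 0 °C; aq. NH4Cl
Reagents that add atoms: vinylmagnesium bromide, C=C[Mg]Br
Why: Grignard 1,2-addition to the ionone-type enone gives the tertiary bis-allylic alcohol, the usual precursor of C15-type Wittig salts, and the two carbinol epimers converge in step 12.

Step 12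
Reactants: 21 ring A vinyl carbinol; 22 triphenylphosphine hydrobromide
Product: 23 {(2E,4E)-3-methyl-5-[(1R,5S)-2,6,6-trimethyl-5-(3-methylbut-2-en-1-yl)cyclohex-2-en-1-yl]penta-2,4-dien-1-yl}triphenylphosphonium bromide
Conditions: PPh3·HBr (1.05 equiv), MeOH, rt, dark; crystallisation
Reagents that add atoms: triphenylphosphine hydrobromide, [Br-].[PH+](c1ccccc1)(c1ccccc1)c1ccccc1
Why: Acid-induced ionisation of the tertiary bis-allylic alcohol and capture of the delocalised cation by triphenylphosphine at the primary terminus (allylic transposition) should give the conjugated dienylphosphonium salt with the 9E isomer favoured, the isolated trisubstituted alkenes surviving this mild acid.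

**Ring B half**

Step 13
Reactants: 24 2,4,4-trimethylcyclohex-2-en-1-one
Product: 25 2,4,4-trimethylcyclohexa-2,5-dien-1-one
Conditions: DDQ (1.2 equiv), TsOH·H2O (cat.), 1,4-dioxane, reflux
Reagents that add atoms: none
Why: Quinone dehydrogenation across C5–C6, as in step 1, gives the cross-conjugated dienone that carries one α-methylated and one unsubstituted enone unit.

Step 14
Reactants: 25 2,4,4-trimethylcyclohexa-2,5-dien-1-one; 3 potassium vinyltrifluoroborate
Product: 26 (5R)-5-ethenyl-2,4,4-trimethylcyclohex-2-en-1-one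
Conditions: [Rh(C2H4)2Cl]2 (2.5 mol %), (R,R)-Ph-bod* (5.5 mol %), Et3N, dioxane/H2O 10:1, 50 °C
Reagents that add atoms: potassium vinyltrifluoroborate, [K+].C=C[B-](F)(F)F
Why: Rhodium-catalysed asymmetric conjugate vinylation should occur only at the α-unsubstituted enone unit, since α-substituted enones are poor acceptors for organorhodium species, and the antipodal diene ligand sets C5 (later C2') as R.

Step 15
Reactants: 26 (5R)-5-ethenyl-2,4,4-trimethylcyclohex-2-en-1-one; 27 hydrogen peroxide
Product: 29 (5S)-5-(2-hydroxyethyl)-2,4,4-trimethylcyclohex-2-en-1-ol (both C1 epimers), via bis(9-BBN) adduct 28 (not isolated)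
Conditions: 9-BBN (2.5 equiv), THF, 0 °C → rt; then 3 M NaOH, 30% H2O2, 0 °C → rt
Reagents that add atoms: hydrogen peroxide, OO
Why: 9-BBN adds anti-Markovnikov to the monosubstituted alkene and also reduces the enone carbonyl by 1,2-hydride delivery (harmless, since step 16 reoxidises it), after which alkaline peroxide converts the C–B bond into the primary alcohol with the trisubstituted ring alkene and the C5 centre untouched.

Step 16
Reactants: 29 diol
Product: 30 2-[(1S)-2,2,4-trimethyl-5-oxocyclohex-3-en-1-yl]acetaldehyde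
Conditions: Dess–Martin periodinane (2.6 equiv), NaHCO3, CH2Cl2, 0 °C → rt
Reagents that add atoms: none
Why: Dess–Martin oxidation converts the primary alcohol into the aldehyde and the allylic alcohol back into the enone under buffered conditions that do not epimerise or enolise the product.

Step 17
Reactants: 30 keto aldehyde; 31 methyl 2-(triphenylphosphoranylidene)propanoate
Product: 32 methyl (2E)-2-methyl-4-[(1S)-2,2,4-trimethyl-5-oxocyclohex-3-en-1-yl]but-2-enoate
Conditions: 31 (1.2 equiv), CH2Cl2, rt → 40 °C
Reagents that add atoms: methyl 2-(triphenylphosphoranylidene)propanoate, COC(=O)C(C)=P(c1ccccc1)(c1ccccc1)c1ccccc1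
Why: Wittig reaction of a stabilised α-branched ylide takes place only at the aldehyde, the enone carbonyl being inert, and gives the trisubstituted enoate with E geometry by the usual preference of stabilised ylides.

Step 18
Reactants: 32 enone enoate; 20 vinylmagnesium bromide; 33 N-phenylbis(trifluoromethanesulfonimide)
Product: 35 methyl (2E)-4-[(1S,5R)-5-ethenyl-4,6,6-trimethyl-3-(trifluoromethylsulfonyloxy)cyclohex-3-en-1-yl]-2-methylbut-2-enoate (1,5-trans), via bromomagnesium enolate 34 (not isolated)
Conditions: CH2=CHMgBr (2.4 equiv), CuBr·SMe2 (1.2 equiv), THF, −78 → −40 °C; then PhNTf2 (1.5 equiv), DMPU, −78 °C → rt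
Reagents that add atoms: vinylmagnesium bromide, C=C[Mg]Br; N-phenylbis(trifluoromethanesulfonimide), O=S(=O)(N(c1ccccc1)S(=O)(=O)C(F)(F)F)C(F)(F)F
Why: Conjugate addition of the vinyl cuprate to the ring enone should proceed by axial attack at C3 on the face opposite the equatorial C5 side chain (the axial C4 methyl shields the other face), which sets C6' trans to C2', and the regiodefined enolate is trapped on oxygen as the triflate, the α-methyl enoate being a much poorer acceptor for cuprates.

Step 19
Reactants: 35 enol triflate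
Product: 36 methyl (2E)-4-[(1R,5S)-5-ethenyl-4,6,6-trimethylcyclohex-3-en-1-yl]-2-methylbut-2-enoate
Conditions: Pd(OAc)2 (5 mol %), PPh3 (10 mol %), HCO2H, n-Bu3N, DMF, 60 °C
Reagents that add atoms: none
Why: Palladium-catalysed formate reduction of the enol triflate (oxidative addition to zerovalent palladium, formate exchange, decarboxylation, C–H reductive elimination) replaces the triflate by hydrogen without moving the double bond, which fixes the C4'=C5' alkene.

Step 20
Reactants: 36 ring B diene ester; 15 methyl vinyl ketone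
Product: 37 methyl (2E)-2-methyl-4-{(1R,5S)-4,6,6-trimethyl-5-[(1E)-3-oxobut-1-en-1-yl]cyclohex-3-en-1-yl}but-2-enoate
Conditions: 15 (5 equiv), second-generation Hoveyda–Grubbs catalyst (5 mol %), 1,4-benzoquinone (10 mol %), CH2Cl2, 40 °C
Reagents that add atoms: methyl vinyl ketone, CC(=O)C=C
Why: Cross-metathesis as in step 9 should engage only the monosubstituted C7'=C8' alkene, the trisubstituted ring alkene and the electron-poor trisubstituted enoate alkene being unreactive, and give the E-enone.

Step 21
Reactants: 37 ring B enone; 20 vinylmagnesium bromide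
Product: 38 methyl (2E)-4-{(1R,5S)-5-[(1E)-3-hydroxy-3-methylpenta-1,4-dien-1-yl]-4,6,6-trimethylcyclohex-3-en-1-yl}-2-methylbut-2-enoate (both carbinol epimers)
Conditions: CH2=CHMgBr (1.2 equiv), THF, −78 °C; aq. NH4Cl
Reagents that add atoms: vinylmagnesium bromide, C=C[Mg]Br
Why: Grignard 1,2-addition is much faster at the methyl ketone than at the hindered conjugated ester at −78 °C and gives the tertiary bis-allylic alcohol, whose carbinol epimers converge in step 22.

Step 22
Reactants: 38 ring B vinyl carbinol; 22 triphenylphosphine hydrobromide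
Product: 39 {(2E,4E)-5-[(1S,5R)-5-[(2E)-4-methoxy-3-methyl-4-oxobut-2-en-1-yl]-2,6,6-trimethylcyclohex-2-en-1-yl]-3-methylpenta-2,4-dien-1-yl}triphenylphosphonium bromide
Conditions: PPh3·HBr (1.05 equiv), MeOH, rt, dark; crystallisation
Reagents that add atoms: triphenylphosphine hydrobromide, [Br-].[PH+](c1ccccc1)(c1ccccc1)c1ccccc1
Why: The same acid-induced allylic transposition as in step 12 gives the conjugated dienylphosphonium salt, the methyl enoate being inert to these conditions.

**Assembly**

Step 23
Reactants: 23 ring A phosphonium bromide; 40 (2E,4E,6E)-2,7-dimethylocta-2,4,6-trienedial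
Product: 42 (2E,4E,6E,8E,10E,12E)-2,7,11-trimethyl-13-[(1R,5S)-2,6,6-trimethyl-5-(3-methylbut-2-en-1-yl)cyclohex-2-en-1-yl]trideca-2,4,6,8,10,12-hexaenal, via ring A ylide 41 (not isolated)
Conditions: 40 (3 equiv), NaOMe (1.1 equiv, added last), CH2Cl2/MeOH, 0 °C → rt; then n-heptane, reflux, N2, dark
Reagents that add atoms: (2E,4E,6E)-2,7-dimethylocta-2,4,6-trienedial, O=C/C(C)=C/C=C/C=C(C)/C=O
Why: Wittig olefination of the semi-stabilised allylic ylide with one carbonyl of the dialdehyde, kept in excess to suppress double condensation, forms C11=C12, and any sterically hindered 11Z isomer should relax to the E form on heating.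

Step 24
Reactants: 39 ring B phosphonium bromide; 42 ring A C30 aldehyde
Product: 44 methyl ester of the target (CO2CH3 in place of CH2OH), via ring B ylide 43 (not isolated)
Conditions: NaOMe (1.2 equiv), CH2Cl2/MeOH, 0 °C → rt; then n-heptane, reflux, N2, dark
Reagents that add atoms: ring A C30 aldehyde 42, CC(C)=CC[C@H]1CC=C(C)[C@@H](/C=C/C(C)=C/C=C/C(C)=C/C=C/C=C(C)/C=O)C1(C)C
Why: The second Wittig olefination joins the ring B ylide to the polyenal at C11'=C12' and completes the C50 skeleton, the methyl ester matching the methoxide base and thermal equilibration again converging the new double bond to E.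

Step 25
Reactants: 44 C50 methyl ester
Product: 45 CNP0304855.1, (2S,6R,2'R,6'S)-2-(3-methylbut-2-enyl)-2'-[(2E)-4-hydroxy-3-methylbut-2-enyl]-ε,ε-carotene
Conditions: iBu2AlH (2.5 equiv), CH2Cl2, −78 → −40 °C; aq. KNaC4H4O6
Reagents that add atoms: none
Why: Hydride reduction of the conjugated ester by 1,2-addition gives the primary allylic alcohol without touching the polyene or any stereocentre, which completes the target.

**Compound list**
1 | 4,4-dimethylcyclohex-2-en-1-one | CC1(C)CCC(=O)C=C1 | starting material
2 | 4,4-dimethylcyclohexa-2,5-dien-1-one | CC1(C)C=CC(=O)C=C1 | intermediate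
3 | potassium vinyltrifluoroborate | [K+].C=C[B-](F)(F)F | starting material
4 | (5S)-5-ethenyl-4,4-dimethylcyclohex-2-en-1-one | C=C[C@@H]1CC(=O)C=CC1(C)C | intermediate
5 | iodomethane | CI | starting material
6 | lithium dienolate of 4 (O–C1=C6, C2=C3), not isolated | [Li+].C=C[C@@H]1C=C([O-])C=CC1(C)C | intermediate
7 | (5R,6R)-5-ethenyl-4,4,6-trimethylcyclohex-2-en-1-one (5,6-trans; the C6 epimer serves equally) | C=C[C@@H]1[C@@H](C)C(=O)C=CC1(C)C | intermediate
8 | tert-butyldimethylsilyl trifluoromethanesulfonate | CC(C)(C)[Si](C)(C)OS(=O)(=O)C(F)(F)F | starting material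
9 | tert-butyl{[(6S)-6-ethenyl-1,5,5-trimethylcyclohexa-1,3-dien-2-yl]oxy}dimethylsilane | C=C[C@@H]1C(C)=C(O[Si](C)(C)C(C)(C)C)C=CC1(C)C | intermediate
10 | phenyl vinyl sulfone | C=CS(=O)(=O)c1ccccc1 | starting material
11 | tert-butyl{[6-ethenyl-1,5,5-trimethyl-8-(phenylsulfonyl)bicyclo[2.2.2]oct-2-en-2-yl]oxy}dimethylsilane, vinyl and sulfonyl syn to the C2=C3 bridge | C=C[C@H]1C(C)(C)[C@H]2C=C(O[Si](C)(C)C(C)(C)C)[C@]1(C)C[C@@H]2S(=O)(=O)c1ccccc1 | intermediate
12 | tert-butyl{[6-ethenyl-1,5,5-trimethylbicyclo[2.2.2]oct-2-en-2-yl]oxy}dimethylsilane, vinyl syn to the C2=C3 bridge | C=C[C@H]1C(C)(C)[C@H]2C=C(O[Si](C)(C)C(C)(C)C)[C@]1(C)CC2 | intermediate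
13 | 6-ethenyl-1,5,5-trimethylbicyclo[2.2.2]octan-2-one, vinyl syn to the carbonyl bridge | C=C[C@H]1C(C)(C)[C@H]2CC(=O)[C@]1(C)CC2 | intermediate
14 | 2-[(1R,5R)-5-ethenyl-4,6,6-trimethylcyclohex-3-en-1-yl]acetaldehyde (arm and vinyl cis) | O=CC[C@H]1CC=C(C)[C@@H](C=C)C1(C)C | intermediate
15 | methyl vinyl ketone | CC(=O)C=C | starting material
16 | 2-{(1R,5R)-4,6,6-trimethyl-5-[(1E)-3-oxobut-1-en-1-yl]cyclohex-3-en-1-yl}acetaldehyde | O=CC[C@H]1CC=C(C)[C@@H](/C=C/C(C)=O)C1(C)C | intermediate
17 | isopropyltriphenylphosphonium iodide | CC(C)[P+](c1ccccc1)(c1ccccc1)c1ccccc1.[I-] | starting material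
18 | isopropylidenetriphenylphosphorane, not isolated | CC(C)=P(c1ccccc1)(c1ccccc1)c1ccccc1 | intermediate
19 | (3E)-4-[(1R,5S)-2,6,6-trimethyl-5-(3-methylbut-2-en-1-yl)cyclohex-2-en-1-yl]but-3-en-2-one | CC(C)=CC[C@H]1CC=C(C)[C@@H](/C=C/C(C)=O)C1(C)C | intermediate
20 | vinylmagnesium bromide | C=C[Mg]Br | starting material
21 | (1E)-3-methyl-1-[(1R,5S)-2,6,6-trimethyl-5-(3-methylbut-2-en-1-yl)cyclohex-2-en-1-yl]penta-1,4-dien-3-ol, both carbinol epimers | CC(C)=CC[C@H]1CC=C(C)[C@@H](/C=C/C(C)(O)C=C)C1(C)C | intermediate
22 | triphenylphosphine hydrobromide | [Br-].[PH+](c1ccccc1)(c1ccccc1)c1ccccc1 | starting material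
23 | {(2E,4E)-3-methyl-5-[(1R,5S)-2,6,6-trimethyl-5-(3-methylbut-2-en-1-yl)cyclohex-2-en-1-yl]penta-2,4-dien-1-yl}triphenylphosphonium bromide | CC(C)=CC[C@H]1CC=C(C)[C@@H](/C=C/C(C)=C/C[P+](c2ccccc2)(c2ccccc2)c2ccccc2)C1(C)C.[Br-] | intermediate
24 | 2,4,4-trimethylcyclohex-2-en-1-one | CC1=CC(C)(C)CCC1=O | starting material
25 | 2,4,4-trimethylcyclohexa-2,5-dien-1-one | CC1=CC(C)(C)C=CC1=O | intermediate
26 | (5R)-5-ethenyl-2,4,4-trimethylcyclohex-2-en-1-one | O=C1C(C)=CC(C)(C)[C@@H](C=C)C1 | intermediate
27 | hydrogen peroxide | OO | starting material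
28 | bis(9-BBN) adduct of 26 (O-borinate at C1, B-alkyl at the side-chain terminus), not isolated | CC1=CC(C)(C)[C@@H](CCB2C3CCCC2CCC3)CC1OB1C2CCCC1CCC2 | intermediate
29 | (5S)-5-(2-hydroxyethyl)-2,4,4-trimethylcyclohex-2-en-1-ol, both C1 epimers | OC1C(C)=CC(C)(C)[C@@H](CCO)C1 | intermediate
30 | 2-[(1S)-2,2,4-trimethyl-5-oxocyclohex-3-en-1-yl]acetaldehyde | O=C1C(C)=CC(C)(C)[C@@H](CC=O)C1 | intermediate
31 | methyl 2-(triphenylphosphoranylidene)propanoate | COC(=O)C(C)=P(c1ccccc1)(c1ccccc1)c1ccccc1 | starting material
32 | methyl (2E)-2-methyl-4-[(1S)-2,2,4-trimethyl-5-oxocyclohex-3-en-1-yl]but-2-enoate | O=C1C(C)=CC(C)(C)[C@@H](C/C=C(\C)C(=O)OC)C1 | intermediate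
33 | N-phenylbis(trifluoromethanesulfonimide) | O=S(=O)(N(c1ccccc1)S(=O)(=O)C(F)(F)F)C(F)(F)F | starting material
34 | bromomagnesium enolate from vinyl addition to 32, not isolated | C=C[C@H]1C(C)=C(O[Mg]Br)C[C@H](C/C=C(\C)C(=O)OC)C1(C)C | intermediate
35 | methyl (2E)-4-[(1S,5R)-5-ethenyl-4,6,6-trimethyl-3-(trifluoromethylsulfonyloxy)cyclohex-3-en-1-yl]-2-methylbut-2-enoate (vinyl trans to side chain) | C=C[C@H]1C(C)=C(OS(=O)(=O)C(F)(F)F)C[C@H](C/C=C(\C)C(=O)OC)C1(C)C | intermediate
36 | methyl (2E)-4-[(1R,5S)-5-ethenyl-4,6,6-trimethylcyclohex-3-en-1-yl]-2-methylbut-2-enoate | C=C[C@H]1C(C)=CC[C@H](C/C=C(\C)C(=O)OC)C1(C)C | intermediate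
37 | methyl (2E)-2-methyl-4-{(1R,5S)-4,6,6-trimethyl-5-[(1E)-3-oxobut-1-en-1-yl]cyclohex-3-en-1-yl}but-2-enoate | CC(=O)/C=C/[C@H]1C(C)=CC[C@H](C/C=C(\C)C(=O)OC)C1(C)C | intermediate
38 | methyl (2E)-4-{(1R,5S)-5-[(1E)-3-hydroxy-3-methylpenta-1,4-dien-1-yl]-4,6,6-trimethylcyclohex-3-en-1-yl}-2-methylbut-2-enoate, both carbinol epimers | C=CC(C)(O)/C=C/[C@H]1C(C)=CC[C@H](C/C=C(\C)C(=O)OC)C1(C)C | intermediate
39 | {(2E,4E)-5-[(1S,5R)-5-[(2E)-4-methoxy-3-methyl-4-oxobut-2-en-1-yl]-2,6,6-trimethylcyclohex-2-en-1-yl]-3-methylpenta-2,4-dien-1-yl}triphenylphosphonium bromide | COC(=O)/C(C)=C/C[C@H]1CC=C(C)[C@H](/C=C/C(C)=C/C[P+](c2ccccc2)(c2ccccc2)c2ccccc2)C1(C)C.[Br-] | intermediate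
40 | (2E,4E,6E)-2,7-dimethylocta-2,4,6-trienedial | O=C/C(C)=C/C=C/C=C(C)/C=O | starting material
41 | ring A ylide (phosphorane from 23), not isolated | CC(C)=CC[C@H]1CC=C(C)[C@@H](/C=C/C(C)=C/C=P(c2ccccc2)(c2ccccc2)c2ccccc2)C1(C)C | intermediate
42 | (2E,4E,6E,8E,10E,12E)-2,7,11-trimethyl-13-[(1R,5S)-2,6,6-trimethyl-5-(3-methylbut-2-en-1-yl)cyclohex-2-en-1-yl]trideca-2,4,6,8,10,12-hexaenal | CC(C)=CC[C@H]1CC=C(C)[C@@H](/C=C/C(C)=C/C=C/C(C)=C/C=C/C=C(C)/C=O)C1(C)C | intermediate
43 | ring B ylide (phosphorane from 39), not isolated | COC(=O)/C(C)=C/C[C@H]1CC=C(C)[C@H](/C=C/C(C)=C/C=P(c2ccccc2)(c2ccccc2)c2ccccc2)C1(C)C | intermediate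
44 | C50 methyl ester, all-E, (2S,6R,2'R,6'S) | CC(C)=CC[C@H]1CC=C(C)[C@@H](/C=C/C(C)=C/C=C/C(C)=C/C=C/C=C(C)/C=C/C=C(C)/C=C/[C@H]2C(C)=CC[C@H](C/C=C(\C)C(=O)OC)C2(C)C)C1(C)C | intermediate
45 | CNP0304855.1, (2S,6R,2'R,6'S)-2-(3-methylbut-2-enyl)-2'-[(2E)-4-hydroxy-3-methylbut-2-enyl]-ε,ε-carotene | CC(C)=CC[C@H]1CC=C(C)[C@@H](/C=C/C(C)=C/C=C/C(C)=C/C=C/C=C(C)/C=C/C=C(C)/C=C/[C@H]2C(C)=CC[C@H](C/C=C(\C)CO)C2(C)C)C1(C)C | target

**Step count**
Total: 25 steps. Longest linear sequence: 15 steps (steps 1–12, then 23–25, from compound 1).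

**Steps most likely to fail**

Step 5. The cycloaddition may be too slow, since one diene terminus is fully substituted and the other lies next to the gem-dimethyl carbon, so that desilylation of the diene or polymerisation of the sulfone competes. The facial bias from C6 may also be incomplete at the temperature needed. Fallback from 7, returning at 13: the same two bonds are made stepwise by an anionic Michael–Michael annulation. Ketone 7 is deprotonated with LiN(iPr)2 in THF at −78 °C to the lithium dienolate F1, which adds through C5 to phenyl vinyl sulfone 10 at −78 °C on the face away from the vinyl group; the α-sulfonyl carbanion then closes onto the enone carbon C2 to give the keto sulfone F2. Desulfonylation with Na(Hg) and Na2HPO4 in MeOH at −20 °C gives ketone 13.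

Step 8. Hydrogen transfer within the radical pair may take other courses (from the C5 methyl to give an exocyclic alkene, or from Ca to C5 to give a ketene), the excited carbonyl may be intercepted by the nearby vinyl group, and the aldehyde formed may be photolysed further. Fallback from 13, returning at 14: the C5–C(=O) bond is cut by oxygen insertion and syn elimination. Baeyer–Villiger oxidation of 13 with buffered mCPBA (NaHCO3, CH2Cl2, 0 °C), in which the tertiary bridgehead migrates and the strained ketone should react before the monosubstituted alkene, gives the bridged lactone F3. Methanolysis with K2CO3 in MeOH gives the hydroxy ester F4, whose tertiary C5 hydroxyl sits on the face of the acetate arm. Dehydration with the Burgess reagent in benzene at 50 °C is a syn elimination that can reach the C4 hydrogen but not the C6 hydrogen on the opposite face, and gives the unsaturated ester F5. Reduction with iBu2AlH in CH2Cl2 at −78 °C gives aldehyde 14.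

Step 18. Addition of the vinyl cuprate to the α-methylated enone, whose β-carbon adjoins a quaternary centre, may be slow; 1,2-addition or attack at the side-chain enoate may compete, and O-triflation of the hindered magnesium enolate may be incomplete. Fallback from 32, returning at 36: the vinyl group is delivered by allylic substitution with transposition, not by conjugate addition. Reduction of 32 with NaBH4 and CeCl3·7H2O in MeOH at −78 °C (Luche reduction, ester untouched) gives the cis-allylic alcohol F6. Esterification with picolinic acid (DCC, DMAP, CH2Cl2) gives the picolinate F7. CH2=CHMgBr with CuBr·SMe2 in THF at −40 °C then displaces it in an anti SN2' reaction, placing vinyl at C6' trans to the C2' side chain and the double bond at C4'=C5', which is compound 36; the triflate 35 and step 19 are bypassed.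

**Further compounds**
F1 | step 5 | lithium dienolate of 7 (O–C1=C6, C2=C3) | [Li+].C=C[C@@H]1C(C)=C([O-])C=CC1(C)C
F2 | step 5 | 6-ethenyl-1,5,5-trimethyl-8-(phenylsulfonyl)bicyclo[2.2.2]octan-2-one, vinyl syn to the carbonyl bridge, either sulfone epimer | C=C[C@H]1C(C)(C)[C@H]2CC(=O)[C@]1(C)CC2S(=O)(=O)c1ccccc1
F3 | step 8 | 7-ethenyl-1,6,6-trimethyl-2-oxabicyclo[3.2.2]nonan-3-one (oxygen inserted between C5 and the carbonyl) | C=C[C@H]1C(C)(C)[C@H]2CC(=O)O[C@]1(C)CC2
F4 | step 8 | methyl 2-(3-ethenyl-4-hydroxy-2,2,4-trimethylcyclohexyl)acetate, hydroxyl on the face of the acetate arm | COC(=O)C[C@H]1CC[C@@](C)(O)[C@@H](C=C)C1(C)C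
F5 | step 8 | methyl 2-[(1R,5R)-5-ethenyl-4,6,6-trimethylcyclohex-3-en-1-yl]acetate | COC(=O)C[C@H]1CC=C(C)[C@@H](C=C)C1(C)C
F6 | step 18 | methyl (2E)-4-[(1S,5R)-5-hydroxy-2,2,4-trimethylcyclohex-3-en-1-yl]-2-methylbut-2-enoate (hydroxyl cis to side chain) | O[C@H]1C(C)=CC(C)(C)[C@@H](C/C=C(\C)C(=O)OC)C1
F7 | step 18 | picolinate ester of F6 | O=C(O[C@H]1C(C)=CC(C)(C)[C@@H](C/C=C(\C)C(=O)OC)C1)c1ccccn1
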